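**Assumption:** the target's (2S,3R,4S,5R) pattern with two identical aryl and two identical CH2OAc groups is a meso (Cs) structure, so only relative configuration has to be controlled. The unsymmetrical intermediates 6–15 are still carried as single enantiomers, fixed by the catalytic step 3.

## Retrosynthetic overview

1. Target 20 ⇐ hexa-ol 19 by lipase-catalysed acetylation of the two primary OH groups (catechols untouched) ⇐ desilylation and debenzylation of tetrahydrofuran 17.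
2. Tetrahydrofuran ring (formed last) ⇐ acid-catalysed cycloetherification of the meso 1,4-diaryl-1,4-diol 16.
3. 16 ⇐ reductive opening of the all-trans α-(hydroxybenzyl)lactone 14 ⇐ aldol, oxidation and chelation-controlled reduction on trans-lactone 10 with aldehyde 11.
4. γ-Lactone ring (formed first) ⇐ Ru-catalysed asymmetric transfer hydrogenation with dynamic kinetic resolution of aroylsuccinate 5, which sets the first stereocentre ⇐ 1 + 2 + 4.

## Route

**Step 1**
Reactants: 1 methyl 3,4-bis(benzyloxy)benzoate; 2 tert-butyl acetate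
Product: 3 tert-butyl 3-[3,4-bis(benzyloxy)phenyl]-3-oxopropanoate
Conditions: LDA (2.2 equiv, commercial solution), 2 (2.2 equiv), THF, −78 °C; then 1, −78 → 0 °C; aq. NH4Cl
Reagents that add atoms: none
Why: Crossed Claisen condensation of the lithium enolate of 2 with the non-enolisable ester 1, driven by deprotonation of the β-keto ester product.

**Step 2**
Reactants: 3 tert-butyl 3-[3,4-bis(benzyloxy)phenyl]-3-oxopropanoate; 4 methyl bromoacetate
Product: 5 1-tert-butyl 4-methyl 2-[3,4-bis(benzyloxy)benzoyl]butanedioate (racemic)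
Conditions: K2CO3 (1.0 equiv), 4 (1.05 equiv), acetone, rt
Reagents that add atoms: none
Why: C-alkylation (SN2) of the soft β-keto ester enolate with a reactive α-bromo ester gives the mono-alkylated aroylsuccinate.

**Step 3**
Reactants: 5 1-tert-butyl 4-methyl 2-[3,4-bis(benzyloxy)benzoyl]butanedioate
Product: 7 tert-butyl (2S,3S)-2-[3,4-bis(benzyloxy)phenyl]-5-oxooxolane-3-carboxylate (trans-lactone), via syn-hydroxy diester 6 (not isolated)
Conditions: RuCl(p-cymene)[(S,S)-TsDPEN] (1 mol%), HCO2H/Et3N (5:2), CH2Cl2, 35 °C; then PPTS (cat.), CH2Cl2, rt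
Reagents that add atoms: none
Why: Noyori asymmetric transfer hydrogenation with dynamic kinetic resolution, in which the α-centre racemises through the enol while the (S,S)-catalyst delivers hydride to one ketone face to give the (S)-carbinol of the syn isomer, which lactonises onto the methyl ester to the trans γ-lactone.

**Step 4**
Reactants: 7 tert-butyl (2S,3S)-2-[3,4-bis(benzyloxy)phenyl]-5-oxooxolane-3-carboxylate
Product: 8 (2S,3S)-2-[3,4-bis(benzyloxy)phenyl]-5-oxooxolane-3-carboxylic acid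
Conditions: TFA/CH2Cl2 (1:4), 0 °C, 1–2 h
Reagents that add atoms: none
Why: Acidolytic cleavage of the tert-butyl ester (loss of isobutene) leaves the lactone, the aryl benzyl ethers and both stereocentres untouched at 0 °C.

**Step 5**
Reactants: 8 (2S,3S)-2-[3,4-bis(benzyloxy)phenyl]-5-oxooxolane-3-carboxylic acid
Product: 9 (4R,5S)-5-[3,4-bis(benzyloxy)phenyl]-4-(hydroxymethyl)oxolan-2-one
Conditions: BH3·SMe2 (1.5 equiv), THF, 0 °C → rt; MeOH quench, aqueous work-up
Reagents that add atoms: none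
Why: Chemoselective borane reduction of a carboxylic acid in the presence of a lactone, via the acyloxyborane.

**Step 6**
Reactants: 9 (4R,5S)-5-[3,4-bis(benzyloxy)phenyl]-4-(hydroxymethyl)oxolan-2-one
Product: 10 (4R,5S)-5-[3,4-bis(benzyloxy)phenyl]-4-{[(tert-butyldiphenylsilyl)oxy]methyl}oxolan-2-one
Conditions: TBDPSCl (1.1 equiv), imidazole (2 equiv), CH2Cl2, 0 °C → rt
Reagents that add atoms: tert-butyl(chloro)diphenylsilane (TBDPSCl), CC(C)(C)[Si](Cl)(c1ccccc1)c1ccccc1
Why: Silylation of the primary alcohol blocks translactonisation and supplies an acid- and base-robust ether for the later steps.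

**Step 7**
Reactants: 10 (4R,5S)-5-[3,4-bis(benzyloxy)phenyl]-4-{[(tert-butyldiphenylsilyl)oxy]methyl}oxolan-2-one; 11 3,4-bis(benzyloxy)benzaldehyde
Product: 12 (3R,4R,5S)-5-[3,4-bis(benzyloxy)phenyl]-3-{[3,4-bis(benzyloxy)phenyl](hydroxy)methyl}-4-{[(tert-butyldiphenylsilyl)oxy]methyl}oxolan-2-one (mixture of carbinol epimers; both are used)
Conditions: LDA (1.1 equiv), THF, −78 °C; then 11, −78 °C; aq. NH4Cl
Reagents that add atoms: none
Why: Aldol addition of the lactone lithium enolate, in which the aldehyde approaches the α-carbon anti to the adjacent CH2OTBDPS group and so sets the α,β-trans relationship (the later 3,4-cis relationship of the tetrahydrofuran).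

**Step 8**
Reactants: 12 aldol adduct (carbinol epimers)
Product: 13 (3R,4R,5S)-3-[3,4-bis(benzyloxy)benzoyl]-5-[3,4-bis(benzyloxy)phenyl]-4-{[(tert-butyldiphenylsilyl)oxy]methyl}oxolan-2-one
Conditions: Dess–Martin periodinane (1.3 equiv), CH2Cl2, rt
Reagents that add atoms: none
Why: Dess–Martin oxidation converges both carbinol epimers to one α-aroyl lactone whose epimerisable α-centre rests in the favoured trans arrangement.

**Step 9**
Reactants: 13 α-aroyl lactone
Product: 14 (3R,4R,5S)-3-{(R)-[3,4-bis(benzyloxy)phenyl](hydroxy)methyl}-5-[3,4-bis(benzyloxy)phenyl]-4-{[(tert-butyldiphenylsilyl)oxy]methyl}oxolan-2-one (syn aldol)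
Conditions: Zn(BH4)2 (pre-formed Et2O solution, 1.5 equiv), CH2Cl2/Et2O, −20 °C; aq. NH4Cl
Reagents that add atoms: none
Why: Chelation-controlled reduction of an α-substituted β-keto ester, in which zinc bridges the ketone and lactone carbonyls and hydride attacks from the α-H side to give the syn (R)-carbinol; the lactone itself is not reduced.

**Step 10**
Reactants: 14 syn-hydroxy lactone
Product: 15 (1R,2S,3R,4S)-1,4-bis[3,4-bis(benzyloxy)phenyl]-2-(hydroxymethyl)-3-{[(tert-butyldiphenylsilyl)oxy]methyl}butane-1,4-diol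
Conditions: LiBH4 (3 equiv), THF, 0 °C → rt; aq. NH4Cl
Reagents that add atoms: none
Why: Hydride reduction of the lactone to the diol opens the ring without touching any stereocentre, the silyl ether or the benzyl ethers.

**Step 11**
Reactants: 15 triol
Product: 16 meso-(1R,2S,3R,4S)-1,4-bis[3,4-bis(benzyloxy)phenyl]-2,3-bis{[(tert-butyldiphenylsilyl)oxy]methyl}butane-1,4-diol
Conditions: TBDPSCl (1.1 equiv), imidazole (2 equiv), CH2Cl2, 0 °C
Reagents that add atoms: tert-butyl(chloro)diphenylsilane (TBDPSCl), CC(C)(C)[Si](Cl)(c1ccccc1)c1ccccc1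
Why: The bulky silyl chloride reacts selectively with the primary alcohol over the two hindered secondary benzylic alcohols, so only the 1,4-diol can cyclise in the next step.

**Step 12**
Reactants: 16 meso bis-silyl diol
Product: 17 meso-(2R,3S,4R,5S)-2,5-bis[3,4-bis(benzyloxy)phenyl]-3,4-bis{[(tert-butyldiphenylsilyl)oxy]methyl}oxolane (aryls 2,5-cis, CH2OSi groups 3,4-cis, each aryl trans to its neighbouring CH2OSi)
Conditions: TsOH·H2O (10 mol%), CH2Cl2, 4 Å MS, 0 °C → rt
Reagents that add atoms: none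
Why: SN1 cycloetherification in which either (enantiotopic) p-alkoxybenzylic alcohol ionises and the other hydroxyl closes the five-membered ring trans to the adjacent CH2OTBDPS group, the kinetically and thermodynamically preferred outcome, while the non-ionised carbinol keeps its configuration.

**Step 13**
Reactants: 17 bis-silyl tetrahydrofuran
Product: 18 [(2R,3S,4R,5S)-2,5-bis[3,4-bis(benzyloxy)phenyl]oxolane-3,4-diyl]dimethanol (meso)
Conditions: TBAF (2.5 equiv), THF, rt; aq. NH4Cl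
Reagents that add atoms: none
Why: Fluoride-mediated desilylation frees both primary alcohols without affecting the benzyl ethers or the ring.

**Step 14**
Reactants: 18 tetra-O-benzyl diol
Product: 19 4,4'-[(2R,3S,4R,5S)-3,4-bis(hydroxymethyl)oxolane-2,5-diyl]di(benzene-1,2-diol) (meso)
Conditions: H2 (1 atm), 10% Pd/C, EtOAc/MeOH, rt, stopped at 4 equiv H2 uptake; filtered under Ar and used directly
Reagents that add atoms: none
Why: Catalytic hydrogenolysis removes the four aryl benzyl ethers much faster than it cleaves the hindered dialkyl benzylic C–O bonds of the ring.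

**Step 15**
Reactants: 19 hexa-ol
Product: 20 [(2R,3S,4R,5S)-2,5-bis(3,4-dihydroxyphenyl)oxolane-3,4-diyl]bis(methylene) diacetate (meso; identical to the target SMILES)
Conditions: immobilised Candida antarctica lipase B (Novozym 435), vinyl acetate (10 equiv), THF, 40 °C, Ar
Reagents that add atoms: vinyl acetate, CC(=O)OC=C
Why: Lipase-catalysed irreversible transesterification acylates the two primary aliphatic alcohols and leaves the four catechol hydroxyls untouched, because phenols are not accepted as nucleophiles by the acyl-enzyme.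

## Compound list

1 | methyl 3,4-bis(benzyloxy)benzoate | COC(=O)c1ccc(OCc2ccccc2)c(OCc2ccccc2)c1 | starting material
2 | tert-butyl acetate | CC(=O)OC(C)(C)C | starting material
3 | tert-butyl 3-[3,4-bis(benzyloxy)phenyl]-3-oxopropanoate | CC(C)(C)OC(=O)CC(=O)c1ccc(OCc2ccccc2)c(OCc2ccccc2)c1 | intermediate
4 | methyl bromoacetate | COC(=O)CBr | starting material
5 | 1-tert-butyl 4-methyl 2-[3,4-bis(benzyloxy)benzoyl]butanedioate (racemic) | COC(=O)CC(C(=O)OC(C)(C)C)C(=O)c1ccc(OCc2ccccc2)c(OCc2ccccc2)c1 | intermediate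
6 | 1-tert-butyl 4-methyl (2S)-2-{(S)-[3,4-bis(benzyloxy)phenyl](hydroxy)methyl}butanedioate (syn; not isolated) | COC(=O)C[C@H](C(=O)OC(C)(C)C)[C@H](O)c1ccc(OCc2ccccc2)c(OCc2ccccc2)c1 | intermediate
7 | tert-butyl (2S,3S)-2-[3,4-bis(benzyloxy)phenyl]-5-oxooxolane-3-carboxylate | O=C1C[C@H](C(=O)OC(C)(C)C)[C@@H](c2ccc(OCc3ccccc3)c(OCc3ccccc3)c2)O1 | intermediate
8 | (2S,3S)-2-[3,4-bis(benzyloxy)phenyl]-5-oxooxolane-3-carboxylic acid | O=C1C[C@H](C(=O)O)[C@@H](c2ccc(OCc3ccccc3)c(OCc3ccccc3)c2)O1 | intermediate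
9 | (4R,5S)-5-[3,4-bis(benzyloxy)phenyl]-4-(hydroxymethyl)oxolan-2-one | O=C1C[C@H](CO)[C@@H](c2ccc(OCc3ccccc3)c(OCc3ccccc3)c2)O1 | intermediate
10 | (4R,5S)-5-[3,4-bis(benzyloxy)phenyl]-4-{[(tert-butyldiphenylsilyl)oxy]methyl}oxolan-2-one | O=C1C[C@H](CO[Si](c2ccccc2)(c2ccccc2)C(C)(C)C)[C@@H](c2ccc(OCc3ccccc3)c(OCc3ccccc3)c2)O1 | intermediate
11 | 3,4-bis(benzyloxy)benzaldehyde | O=Cc1ccc(OCc2ccccc2)c(OCc2ccccc2)c1 | starting material
12 | (3R,4R,5S)-5-[3,4-bis(benzyloxy)phenyl]-3-{[3,4-bis(benzyloxy)phenyl](hydroxy)methyl}-4-{[(tert-butyldiphenylsilyl)oxy]methyl}oxolan-2-one (carbinol epimer mixture) | O=C1[C@@H](C(O)c2ccc(OCc3ccccc3)c(OCc3ccccc3)c2)[C@H](CO[Si](c2ccccc2)(c2ccccc2)C(C)(C)C)[C@@H](c2ccc(OCc3ccccc3)c(OCc3ccccc3)c2)O1 | intermediate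
13 | (3R,4R,5S)-3-[3,4-bis(benzyloxy)benzoyl]-5-[3,4-bis(benzyloxy)phenyl]-4-{[(tert-butyldiphenylsilyl)oxy]methyl}oxolan-2-one | O=C1[C@@H](C(=O)c2ccc(OCc3ccccc3)c(OCc3ccccc3)c2)[C@H](CO[Si](c2ccccc2)(c2ccccc2)C(C)(C)C)[C@@H](c2ccc(OCc3ccccc3)c(OCc3ccccc3)c2)O1 | intermediate
14 | (3R,4R,5S)-3-{(R)-[3,4-bis(benzyloxy)phenyl](hydroxy)methyl}-5-[3,4-bis(benzyloxy)phenyl]-4-{[(tert-butyldiphenylsilyl)oxy]methyl}oxolan-2-one | O=C1[C@@H]([C@@H](O)c2ccc(OCc3ccccc3)c(OCc3ccccc3)c2)[C@H](CO[Si](c2ccccc2)(c2ccccc2)C(C)(C)C)[C@@H](c2ccc(OCc3ccccc3)c(OCc3ccccc3)c2)O1 | intermediate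
15 | (1R,2S,3R,4S)-1,4-bis[3,4-bis(benzyloxy)phenyl]-2-(hydroxymethyl)-3-{[(tert-butyldiphenylsilyl)oxy]methyl}butane-1,4-diol | OC[C@@H]([C@@H](O)c1ccc(OCc2ccccc2)c(OCc2ccccc2)c1)[C@H](CO[Si](c1ccccc1)(c1ccccc1)C(C)(C)C)[C@H](O)c1ccc(OCc2ccccc2)c(OCc2ccccc2)c1 | intermediate
16 | meso-(1R,2S,3R,4S)-1,4-bis[3,4-bis(benzyloxy)phenyl]-2,3-bis{[(tert-butyldiphenylsilyl)oxy]methyl}butane-1,4-diol | CC(C)(C)[Si](c1ccccc1)(c1ccccc1)OC[C@@H]([C@@H](O)c1ccc(OCc2ccccc2)c(OCc2ccccc2)c1)[C@H](CO[Si](c1ccccc1)(c1ccccc1)C(C)(C)C)[C@H](O)c1ccc(OCc2ccccc2)c(OCc2ccccc2)c1 | intermediate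
17 | meso-(2R,3S,4R,5S)-2,5-bis[3,4-bis(benzyloxy)phenyl]-3,4-bis{[(tert-butyldiphenylsilyl)oxy]methyl}oxolane | CC(C)(C)[Si](c1ccccc1)(c1ccccc1)OC[C@@H]1[C@H](CO[Si](c2ccccc2)(c2ccccc2)C(C)(C)C)[C@@H](c2ccc(OCc3ccccc3)c(OCc3ccccc3)c2)O[C@H]1c1ccc(OCc2ccccc2)c(OCc2ccccc2)c1 | intermediate
18 | [(2R,3S,4R,5S)-2,5-bis[3,4-bis(benzyloxy)phenyl]oxolane-3,4-diyl]dimethanol | OC[C@@H]1[C@H](CO)[C@@H](c2ccc(OCc3ccccc3)c(OCc3ccccc3)c2)O[C@H]1c1ccc(OCc2ccccc2)c(OCc2ccccc2)c1 | intermediate
19 | 4,4'-[(2R,3S,4R,5S)-3,4-bis(hydroxymethyl)oxolane-2,5-diyl]di(benzene-1,2-diol) | OC[C@@H]1[C@H](CO)[C@@H](c2ccc(O)c(O)c2)O[C@H]1c1ccc(O)c(O)c1 | intermediate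
20 | [(2R,3S,4R,5S)-2,5-bis(3,4-dihydroxyphenyl)oxolane-3,4-diyl]bis(methylene) diacetate (CNP0416169.1) | CC(=O)OC[C@@H]1[C@H](COC(C)=O)[C@@H](c2ccc(O)c(O)c2)O[C@H]1c1ccc(O)c(O)c1 | target

## Summary

Total step count: 15.
Longest linear sequence: 15 steps (1 → 20); aldehyde 11 is commercial and enters at step 7.

**Three steps most likely to fail**

Step 3 (transfer hydrogenation with dynamic kinetic resolution): the syn/anti ratio for an α-alkyl aroylacetate is the least certain selectivity in the route. Fallback, setting out from 3 and returning at 7: reduce the unsubstituted β-keto ester 3 with the same Ru/(S,S)-TsDPEN catalyst and HCO2H/Et3N, which needs no dynamic resolution, to tert-butyl (S)-3-[3,4-bis(benzyloxy)phenyl]-3-hydroxypropanoate F1. Fráter–Seebach alkylation of its dianion (LDA 2.2 equiv, THF, −78 → −20 °C) with 4 gives the anti product 1-tert-butyl 4-methyl (2R)-2-{(S)-[3,4-bis(benzyloxy)phenyl](hydroxy)methyl}butanedioate F2. Catalytic PPTS closes this to the cis-lactone tert-butyl (2S,3R)-2-[3,4-bis(benzyloxy)phenyl]-5-oxooxolane-3-carboxylate F3. Catalytic DBU in toluene at rt then epimerises the ester-bearing carbon to the more stable trans-lactone 7.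

Step 9 (chelation-controlled reduction): the syn selectivity on a cyclic α-aroyl lactone could be lower than in acyclic cases. Fallback, setting out from 12 and returning at 17, which replaces kinetic control at the carbinol by thermodynamic control at the ring stage: reduce the aldol epimer mixture 12 directly with LiBH4 to the triol 1,4-bis[3,4-bis(benzyloxy)phenyl]-2-(hydroxymethyl)-3-{[(tert-butyldiphenylsilyl)oxy]methyl}butane-1,4-diol (C1 epimers) F4. Silylate the primary alcohol with TBDPSCl/imidazole to the bis-silyl diol (C1 epimers) F5. Cyclise with BF3·OEt2 (1 equiv) in CH2Cl2 at 0 °C → rt, where reversible ionisation of the p-alkoxybenzylic C–O bonds funnels every epimer to the isomer with each aryl trans to its neighbour, which is 17. The reaction must be stopped before Friedel–Crafts closure to an aryltetralin competes.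

Step 14 (hydrogenolysis): the ring benzylic C–O bonds may be over-reduced, and the free catechol hexa-ol is air-sensitive. Fallback, setting out from 18 and returning at 20: acetylate 18 (Ac2O, pyridine, DMAP, CH2Cl2) to [(2R,3S,4R,5S)-2,5-bis[3,4-bis(benzyloxy)phenyl]oxolane-3,4-diyl]bis(methylene) diacetate F6. Then remove the four aryl benzyl groups non-reductively with BCl3 and pentamethylbenzene in CH2Cl2 at −78 °C; pentamethylbenzene traps the benzyl cations and the acetates survive, giving 20 directly.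

## Further compounds

F1 | step 3 | tert-butyl (S)-3-[3,4-bis(benzyloxy)phenyl]-3-hydroxypropanoate | CC(C)(C)OC(=O)C[C@H](O)c1ccc(OCc2ccccc2)c(OCc2ccccc2)c1
F2 | step 3 | 1-tert-butyl 4-methyl (2R)-2-{(S)-[3,4-bis(benzyloxy)phenyl](hydroxy)methyl}butanedioate | COC(=O)C[C@@H](C(=O)OC(C)(C)C)[C@H](O)c1ccc(OCc2ccccc2)c(OCc2ccccc2)c1
F3 | step 3 | tert-butyl (2S,3R)-2-[3,4-bis(benzyloxy)phenyl]-5-oxooxolane-3-carboxylate | O=C1C[C@@H](C(=O)OC(C)(C)C)[C@@H](c2ccc(OCc3ccccc3)c(OCc3ccccc3)c2)O1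
F4 | step 9 | (2S,3R,4S)-1,4-bis[3,4-bis(benzyloxy)phenyl]-2-(hydroxymethyl)-3-{[(tert-butyldiphenylsilyl)oxy]methyl}butane-1,4-diol (C1 epimer mixture) | OC[C@@H](C(O)c1ccc(OCc2ccccc2)c(OCc2ccccc2)c1)[C@H](CO[Si](c1ccccc1)(c1ccccc1)C(C)(C)C)[C@H](O)c1ccc(OCc2ccccc2)c(OCc2ccccc2)c1
F5 | step 9 | (2S,3R,4S)-1,4-bis[3,4-bis(benzyloxy)phenyl]-2,3-bis{[(tert-butyldiphenylsilyl)oxy]methyl}butane-1,4-diol (C1 epimer mixture) | CC(C)(C)[Si](c1ccccc1)(c1ccccc1)OC[C@@H](C(O)c1ccc(OCc2ccccc2)c(OCc2ccccc2)c1)[C@H](CO[Si](c1ccccc1)(c1ccccc1)C(C)(C)C)[C@H](O)c1ccc(OCc2ccccc2)c(OCc2ccccc2)c1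
F6 | step 14 | [(2R,3S,4R,5S)-2,5-bis[3,4-bis(benzyloxy)phenyl]oxolane-3,4-diyl]bis(methylene) diacetate | CC(=O)OC[C@@H]1[C@H](COC(C)=O)[C@@H](c2ccc(OCc3ccccc3)c(OCc3ccccc3)c2)O[C@H]1c1ccc(OCc2ccccc2)c(OCc2ccccc2)c1
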